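**Assumption:** the SMILES has no stereodescriptor and the molecule has no stereocentre, so the hindered C6–C8'' axis is treated as undefined and the compound is made as drawn, racemic about that axis.

## Retrosynthetic overview
1. The target comes from its 5'',7''-di-O-benzyl ether by global hydrogenolysis in the last step.
2. The key disconnection is the C6–C8'' biaryl bond. Both carbons are enol-type donor positions of phloroglucinol-like rings A.
3. C8'' is inverted to an aryl-cation (vinylogous enolonium) equivalent, a C8-bound phenyl-λ3-iodonium made by direct C–H iodanylation. The unfunctionalised C6–H of genkwanin is the nucleophile.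
4. The iodonium half comes from 5,7-di-O-benzylacacetin, made from acacetin. The nucleophile half is genkwanin, made from apigenin by 7-O-methylation.
5. No ring is built. Rings A, B and C of both halves are bought intact, and the only skeletal bond formed is the inter-flavone bond, in the penultimate step.

## Route

Step 1
Reactants: 1 apigenin (5,7,4'-trihydroxyflavone)
Product: 2 genkwanin (5,4'-dihydroxy-7-methoxyflavone)
Conditions: MeI (1.05 equiv), K2CO3 (1.0 equiv), DMF, 0 °C to rt, 16 h
Reagents that add atoms: methyl iodide (MeI), SMILES CI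
Why: Williamson etherification is selective for the 7-OH because it is a vinylogous carboxylic acid and the most acidic OH, whereas the 5-OH is locked in a hydrogen bond to C4=O and the 4'-OH is clearly less acidic, so limiting base and MeI alkylate O7 only.

Step 2
Reactants: 3 acacetin (5,7-dihydroxy-4'-methoxyflavone)
Product: 4 5,7-bis(benzyloxy)-2-(4-methoxyphenyl)-4H-chromen-4-one (5,7-di-O-benzylacacetin)
Conditions: BnBr (3 equiv), K2CO3 (4 equiv), DMF, 80 °C, 16 h
Reagents that add atoms: benzyl bromide (BnBr), SMILES BrCc1ccccc1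
Why: Exhaustive Williamson benzylation works because heat and excess reagent also alkylate the chelated 5-OH, and capping both oxygens removes every oxidisable phenol and switches the electrophile-accepting site of ring A from C6 to C8.

Step 3
Reactants: 4 5,7-di-O-benzylacacetin; 2 genkwanin
Product: 7 5,7-bis(benzyloxy)-8-[5-hydroxy-2-(4-hydroxyphenyl)-7-methoxy-4-oxo-4H-chromen-6-yl]-2-(4-methoxyphenyl)-4H-chromen-4-one, via flavon-8-yl(phenyl)iodonium tosylate 5 (not isolated), via flavon-8-yl(phenyl)iodonium bromide 6 (not isolated)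
Conditions: PhI(OH)OTs (1.0 equiv), (CF3)2CHOH, rt, 3 h; then 2 (1.5 equiv), Me3SiBr (2 equiv), rt, 12 h
Reagents that add atoms: none
Why: Proposed new method: PhI(OH)OTs ionised by (CF3)2CHOH is attacked by the less hindered, triply O-activated C8 of 4 (the site where 5,7-dialkoxyflavones are halogenated) to give the C-bound λ3-iodane 5, an aryl-cation (vinylogous enolonium) equivalent; Me3SiBr swaps tosylate for bromide (6), charge transfer from the electron-rich flavonyl ring to trivalent iodine makes the ipso carbon the acceptor, C6 of 2 (the site where 5-hydroxy-7-methoxyflavones are halogenated) attacks it, and loss of PhI and HBr rearomatises both rings; the closest known reaction type is the Kita-type hypervalent-iodine C–H/C–H cross-coupling, in which thienyl- or alkoxyaryl(phenyl)iodonium salts made in situ in (CF3)2CHOH undergo Me3SiBr-triggered ipso substitution by a second electron-rich arene with transfer of the electron-rich aryl and not of phenyl; no stereocentre is formed and the new axis arises racemic.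

Step 4
Reactants: 7 5'',7''-di-O-benzyl biflavone
Product: 8 8-[5-hydroxy-2-(4-hydroxyphenyl)-7-methoxy-4-oxo-4H-chromen-6-yl]-5,7-dihydroxy-2-(4-methoxyphenyl)-4H-chromen-4-one (target, 7,4'''-di-O-methylagathisflavone)
Conditions: H2 (1 atm), Pd/C (10 wt% Pd), THF–MeOH 1:1, rt, 6 h
Reagents that add atoms: none
Why: Catalytic hydrogenolysis cleaves the two aryl benzyl ethers, while the chromone C2=C3 bonds, both methyl ethers and the biaryl bond are inert at 1 atm and rt.

## Compound list
1 | apigenin | O=c1cc(-c2ccc(O)cc2)oc2cc(O)cc(O)c12 | starting material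
2 | genkwanin | COc1cc(O)c2c(=O)cc(-c3ccc(O)cc3)oc2c1 | intermediate
3 | acacetin | COc1ccc(-c2cc(=O)c3c(O)cc(O)cc3o2)cc1 | starting material
4 | 5,7-di-O-benzylacacetin | COc1ccc(-c2cc(=O)c3c(OCc4ccccc4)cc(OCc4ccccc4)cc3o2)cc1 | intermediate
5 | [5,7-bis(benzyloxy)-2-(4-methoxyphenyl)-4-oxo-4H-chromen-8-yl](phenyl)iodonium tosylate | COc1ccc(-c2cc(=O)c3c(OCc4ccccc4)cc(OCc4ccccc4)c([I+]c4ccccc4)c3o2)cc1.Cc1ccc(S(=O)(=O)[O-])cc1 | intermediate
6 | [5,7-bis(benzyloxy)-2-(4-methoxyphenyl)-4-oxo-4H-chromen-8-yl](phenyl)iodonium bromide | COc1ccc(-c2cc(=O)c3c(OCc4ccccc4)cc(OCc4ccccc4)c([I+]c4ccccc4)c3o2)cc1.[Br-] | intermediate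
7 | 5'',7''-di-O-benzyl-7,4'''-di-O-methylagathisflavone | COc1ccc(-c2cc(=O)c3c(OCc4ccccc4)cc(OCc4ccccc4)c(-c4c(OC)cc5oc(-c6ccc(O)cc6)cc(=O)c5c4O)c3o2)cc1 | intermediate
8 | 7,4'''-di-O-methylagathisflavone (CNP0253922.0) | COc1ccc(-c2cc(=O)c3c(O)cc(O)c(-c4c(OC)cc5oc(-c6ccc(O)cc6)cc(=O)c5c4O)c3o2)cc1 | target

## Step count and risks
Total step count: 4. Longest linear sequence: 3 (3 → 4 → 7 → 8, or 1 → 2 → 7 → 8).

**Most likely to fail: step 3.**
- Phenyl could be transferred instead of the flavonyl group.
- Compound 2 could attack through C8 instead of C6.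
- Compound 4 could homocouple.
- The tetra-ortho-substituted bond may simply form too slowly.
- Exactly one equivalent of PhI(OH)OTs is used, so the free phenols of 2 never meet the oxidant.
- Partial loss of the peri 5''-O-benzyl group to HBr is harmless, because step 4 removes it anyway.

The fallback sets out from 4 and 2 and comes back at 8. It keeps C8'' as the acceptor but replaces ipso substitution at iodine by ligand coupling at tetravalent lead (Pinhey-type arylation of a phenoxide), which fixes both sites by covalent bonds. Compound 4 is iodinated with NIS and cat. CF3CO2H in MeCN at rt to give 8-iodo-5,7-bis(benzyloxy)-4'-methoxyflavone F1. This is stannylated with (Bu3Sn)2 and Pd(PPh3)4 in toluene at 110 °C to give 8-(tributylstannyl)-5,7-bis(benzyloxy)-4'-methoxyflavone F2. Tin–lead exchange with Pb(OAc)4 and cat. Hg(OAc)2 in CHCl3 at 40 °C gives [5,7-bis(benzyloxy)-4'-methoxyflavon-8-yl]lead triacetate F3. In parallel, 2 is capped at its only unchelated phenol with BnBr (1.1 equiv) and K2CO3 in refluxing acetone to give 4'-O-benzylgenkwanin F4. The lithium 5-phenoxide of F4 (LiHMDS, toluene, −20 °C) displaces one acetate of F3 in the presence of pyridine. The aryl group then migrates from lead to C6, the only free ortho carbon, giving 5'',7'',4'-tri-O-benzyl-7,4'''-di-O-methylagathisflavone F5. Under the conditions of step 4, F5 gives 8.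

**Second: step 1.** Over-methylation to the 7,4'-dimethyl ether or a poorly separable mixture is the risk. The fallback sets out from 1 and comes back at 2, replacing pKa-controlled alkylation by a protect–unmask sequence. Compound 1 is peracetylated (Ac2O, pyridine, rt) to give apigenin 5,7,4'-triacetate F6. PhSH and imidazole in NMP at 0 °C remove only the 7-acetate, the ester of the best phenoxide leaving group, to give apigenin 5,4'-diacetate F7. The single free OH is methylated under neutral Mitsunobu conditions (MeOH, PPh3, DIAD, THF) to give genkwanin 5,4'-diacetate F8. Methanolysis (cat. K2CO3, MeOH, rt) returns 2.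

**Third: step 4.** The risks are poor solubility of the biflavone on the catalyst, slow cleavage of the hindered 7''-O-benzyl group, and creeping reduction of a chromone C2=C3 bond. The fallback sets out from 7 and comes back at 8. It replaces reduction by Lewis-acid ether cleavage with a cation trap, using BCl3 (6 equiv) and pentamethylbenzene (6 equiv) in CH2Cl2 at −78 °C. These conditions remove aryl benzyl ethers and spare the 7- and 4'''-methyl ethers, neither of which is ortho to a carbonyl group. New compounds on this path: none F0.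

## Further compounds
F1 | step 3 | 8-iodo-5,7-bis(benzyloxy)-4'-methoxyflavone | COc1ccc(-c2cc(=O)c3c(OCc4ccccc4)cc(OCc4ccccc4)c(I)c3o2)cc1
F2 | step 3 | 8-(tributylstannyl)-5,7-bis(benzyloxy)-4'-methoxyflavone | CCCC[Sn](CCCC)(CCCC)c1c(OCc2ccccc2)cc(OCc2ccccc2)c2c(=O)cc(-c3ccc(OC)cc3)oc12
F3 | step 3 | [5,7-bis(benzyloxy)-4'-methoxyflavon-8-yl]lead triacetate | CC(=O)O[Pb](OC(C)=O)(OC(C)=O)c1c(OCc2ccccc2)cc(OCc2ccccc2)c2c(=O)cc(-c3ccc(OC)cc3)oc12
F4 | step 3 | 4'-O-benzylgenkwanin | COc1cc(O)c2c(=O)cc(-c3ccc(OCc4ccccc4)cc3)oc2c1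
F5 | step 3 | 5'',7'',4'-tri-O-benzyl-7,4'''-di-O-methylagathisflavone | COc1ccc(-c2cc(=O)c3c(OCc4ccccc4)cc(OCc4ccccc4)c(-c4c(OC)cc5oc(-c6ccc(OCc7ccccc7)cc6)cc(=O)c5c4O)c3o2)cc1
F6 | step 1 | apigenin 5,7,4'-triacetate | CC(=O)Oc1ccc(-c2cc(=O)c3c(OC(C)=O)cc(OC(C)=O)cc3o2)cc1
F7 | step 1 | apigenin 5,4'-diacetate | CC(=O)Oc1ccc(-c2cc(=O)c3c(OC(C)=O)cc(O)cc3o2)cc1
F8 | step 1 | genkwanin 5,4'-diacetate | COc1cc(OC(C)=O)c2c(=O)cc(-c3ccc(OC(C)=O)cc3)oc2c1
F0 | step 4 | none | none
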